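## Retrosynthetic overview

- The (2S)-flavanone comes from desilylation of its 7-O-TBS ether, which comes from DDQ aromatisation of a tetrahydrochromenone cycloadduct.
- That cycloadduct arises from an intramolecular Diels–Alder reaction of an O-tethered Danishefsky-type diene onto a terminal ynone, which closes rings A and C together (bonds C8a–C4a and C6–C5).
- The Diels–Alder precursor comes from soft enolisation of a vinylogous ester, made by oxa-Michael addition of an (S)-β-hydroxy ynone to but-3-yn-2-one (O1–C8a exists before any ring is closed).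
- The (S)-β-hydroxy ynone comes from a catalytic asymmetric aldol of 4-(trimethylsilyl)but-3-yn-2-one with the ring-B aldehyde, itself from double Stille prenylation of 3,5-dibromo-4-methoxybenzaldehyde; this sets C2 and no later step breaks a bond to C2.
- Ring order: B is purchased; A and C are formed simultaneously.

Assumption: the target stereocentre reads as (2S) from the SMILES, and compound 1 is bought as a catalogue item (otherwise it is one O-methylation from 3,5-dibromo-4-hydroxybenzaldehyde).

Throughout, Ar = 4-methoxy-3,5-bis(3-methylbut-2-en-1-yl)phenyl.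

## Route

**Step 1**
Reactants: 1, 3,5-dibromo-4-methoxybenzaldehyde; 2, tributyl(3-methylbut-2-en-1-yl)stannane (2.5 equiv)
Product: 3, 4-methoxy-3,5-bis(3-methylbut-2-en-1-yl)benzaldehyde (Ar–CHO)
Conditions: Pd(PPh3)4 (8 mol%), DMF, 100 °C; aq. KF work-up
Reagents that add atoms: 2, tributyl(prenyl)stannane, CCCC[Sn](CCCC)(CCCC)CC=C(C)C (two prenyl groups)
Why: Double Stille allyl–aryl coupling, which with Pd(PPh3)4 gives mainly the linear (α) prenyl product (minor reverse-prenyl isomer removed by chromatography); the neutral conditions leave the aldehyde untouched because allylstannanes do not add to C=O without a Lewis acid.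

**Step 2**
Reactants: 3, Ar–CHO; 4, 4-(trimethylsilyl)but-3-yn-2-one (3 equiv)
Product: 5, (S)-5-hydroxy-5-Ar-1-(trimethylsilyl)pent-1-yn-3-one
Conditions: Et2Zn (20 mol%), (R,R)-ProPhenol (10 mol%), 4 Å MS, THF, 0 °C
Reagents that add atoms: 4, CC(=O)C#C[Si](C)(C)C
Why: Direct catalytic asymmetric aldol of a methyl ynone (dinuclear Zn–ProPhenol), in which the zinc enolate of 4 adds to the Si face of the non-enolisable aldehyde to set the only stereocentre as (S); the ligand enantiomer is the one that gives Si-face addition (confirm (S) by Mosher ester and use the antipodal ligand if needed), and the C-silyl cap blocks conjugate addition to the ynone.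

**Step 3**
Reactants: 5; 6, but-3-yn-2-one (1.5 equiv)
Product: 7, (S,E)-5-Ar-5-[(3-oxobut-1-en-1-yl)oxy]-1-(trimethylsilyl)pent-1-yn-3-one
Conditions: PMe3 (10 mol%), CH2Cl2, 0 °C, 30 min; evaporate volatiles
Reagents that add atoms: 6, CC(=O)C#C
Why: Phosphine-catalysed oxa-Michael addition of an alcohol to a terminal ynone gives the (E)-β-alkoxy enone; the TMS group shields the substrate's own ynone, and the C2–O bond is not broken, so (S) is retained.

**Step 4**
Reactants: 7
Product: 8, (S,E)-5-Ar-5-[(3-oxobut-1-en-1-yl)oxy]pent-1-yn-3-one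
Conditions: Na2B4O7·10H2O (10 mol%), MeOH–THF, 0 °C, 10 min; pH 7 buffer
Reagents that add atoms: none
Why: Protodesilylation of an alkynyl ketone, whose C(sp)–Si bond is cleaved by very weak base, which is mild enough to spare the vinylogous ester, the β-alkoxy ketone and the prenyl groups.

**Step 5**
Reactants: 8
Product: 9, (S,E)-5-Ar-5-{[3-(tert-butyldimethylsilyloxy)buta-1,3-dien-1-yl]oxy}pent-1-yn-3-one (used crude)
Conditions: TBSOTf (1.1 equiv), i-Pr2NEt (1.5 equiv), Et2O, −78 → −20 °C; pentane, filter through basic alumina, concentrate cold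
Reagents that add atoms: tert-butyldimethylsilyl triflate, CC(C)(C)[Si](C)(C)OS(=O)(=O)C(F)(F)F
Why: Soft enolisation (silyl triflate/amine), in which the far more Lewis-basic vinylogous-ester carbonyl is O-silylated in preference to the ynone carbonyl and loses a methyl proton to give the Danishefsky-type (E)-1-alkoxy-3-silyloxydiene; the hindered amine avoids conjugate addition to the terminal ynone.

**Step 6 (key step)**
Reactants: 9
Product: 10, (2S)-2-Ar-7-(tert-butyldimethylsilyloxy)-2,3,6,8a-tetrahydro-4H-chromen-4-one (C4a=C5 and C7=C8 double bonds; mixture of C8a epimers; kept in solution and not isolated)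
Conditions: PhMe (5 mM), BHT (cat.), 70 °C, Ar
Reagents that add atoms: none
Why: Proposed new method: a type-1 intramolecular Diels–Alder reaction in which the four-atom tether (O1–C2–C3–C4) forces fused bonding of C8a to C4a and C6 to C5, matching the electronic preference (silyl enol ether CH2 terminus to ynone β-carbon) and closing rings A and C at once; the closest known reactions are IMDA of dienyl ynones and Danishefsky-diene/ynone benzannulation. C2 is a spectator, so (S) is carried through, and the new C8a centre is removed in the next step.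

**Step 7**
Reactants: 10 (toluene solution from step 6)
Product: 11, (S)-2-Ar-7-(tert-butyldimethylsilyloxy)chroman-4-one
Conditions: DDQ (1.05 equiv), NaHCO3 (s), PhMe, −20 → 0 °C; filter through Celite and a short silica pad
Reagents that add atoms: none
Why: DDQ dehydrogenative aromatisation of a 1,4-cyclohexadiene, in which DDQ abstracts the α-oxy, doubly allylic C8a hydride (cation stabilised by O1 and the 7-silyloxy group) and loss of H6 aromatises ring A without cleaving C8a–O1; the buffer and low temperature protect the prenyl groups, and C2 is untouched.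

**Step 8**
Reactants: 11
Product: 12, abyssinone IV 4'-OMe ether, (S)-7-hydroxy-2-Ar-chroman-4-one
Conditions: TBAF/AcOH (1:1, 1.2 equiv), THF, 0 °C
Reagents that add atoms: none
Why: Fluoride cleavage of an aryl silyl ether; buffering with AcOH prevents base-induced retro-oxa-Michael opening to the 2'-hydroxychalcone, which would racemise C2.

## Compound list

1 | 3,5-dibromo-4-methoxybenzaldehyde | COc1c(Br)cc(C=O)cc1Br | starting material
2 | tributyl(3-methylbut-2-en-1-yl)stannane | CCCC[Sn](CCCC)(CCCC)CC=C(C)C | starting material
3 | 4-methoxy-3,5-bis(3-methylbut-2-en-1-yl)benzaldehyde | COc1c(CC=C(C)C)cc(C=O)cc1CC=C(C)C | intermediate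
4 | 4-(trimethylsilyl)but-3-yn-2-one | CC(=O)C#C[Si](C)(C)C | starting material
5 | (S)-5-hydroxy-5-Ar-1-(trimethylsilyl)pent-1-yn-3-one | COc1c(CC=C(C)C)cc([C@@H](O)CC(=O)C#C[Si](C)(C)C)cc1CC=C(C)C | intermediate
6 | but-3-yn-2-one | CC(=O)C#C | starting material
7 | (S,E)-5-Ar-5-[(3-oxobut-1-en-1-yl)oxy]-1-(trimethylsilyl)pent-1-yn-3-one | COc1c(CC=C(C)C)cc([C@@H](O/C=C/C(C)=O)CC(=O)C#C[Si](C)(C)C)cc1CC=C(C)C | intermediate
8 | (S,E)-5-Ar-5-[(3-oxobut-1-en-1-yl)oxy]pent-1-yn-3-one | COc1c(CC=C(C)C)cc([C@@H](O/C=C/C(C)=O)CC(=O)C#C)cc1CC=C(C)C | intermediate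
9 | (S,E)-5-Ar-5-{[3-(tert-butyldimethylsilyloxy)buta-1,3-dien-1-yl]oxy}pent-1-yn-3-one | COc1c(CC=C(C)C)cc([C@@H](O/C=C/C(=C)O[Si](C)(C)C(C)(C)C)CC(=O)C#C)cc1CC=C(C)C | intermediate
10 | (2S)-2-Ar-7-(tert-butyldimethylsilyloxy)-2,3,6,8a-tetrahydro-4H-chromen-4-one | COc1c(CC=C(C)C)cc([C@@H]2CC(=O)C3=CCC(O[Si](C)(C)C(C)(C)C)=CC3O2)cc1CC=C(C)C | intermediate
11 | (S)-2-Ar-7-(tert-butyldimethylsilyloxy)chroman-4-one | COc1c(CC=C(C)C)cc([C@@H]2CC(=O)c3ccc(O[Si](C)(C)C(C)(C)C)cc3O2)cc1CC=C(C)C | intermediate
12 | abyssinone IV 4'-OMe ether, (S)-7-hydroxy-2-Ar-chroman-4-one | COc1c(CC=C(C)C)cc([C@@H]2CC(=O)c3ccc(O)cc3O2)cc1CC=C(C)C | target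

## Step count and risks

Total steps: 8. Longest linear sequence: 8 (1 → 3 → 5 → 7 → 8 → 9 → 10 → 11 → 12); compounds 2, 4 and 6 are purchased. Steps 6 and 7 are run in the same flask without isolating 10.

Steps most likely to fail:

1. **Step 6 (intramolecular Diels–Alder).** Diene 9 may oligomerise, or cycloadduct 10 may eject O1 by vinylogous β-elimination at 70 °C, giving a ring-opened 4-silyloxyphenyl ketone. Fallback: build the rings one after the other. Cyclise desilylated 5 by 6-endo-dig oxa-Michael addition to (S)-2-Ar-2,3-dihydro-4H-pyran-4-one, α-iodinate (I2/pyridine), and annulate ring A by intermolecular Diels–Alder with Danishefsky's diene (aromatisation by loss of HI and MeOH, with O1 vinylic and unable to leave).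
2. **Step 7 (DDQ aromatisation).** DDQ may attack a prenyl CH2 or the electron-rich ring B instead of the C8a hydride. Fallback: reorder the route so the oxidant never meets a prenyl group. Carry the two aryl bromides of 1 through steps 2–7 and perform the double Stille prenylation last, on the dibromo analogue of 11, before desilylation.
3. **Step 5 (soft enolisation).** The ynone may be silylated competitively, or the activated vinylogous ester may undergo benzylic ionisation or E1cB loss. Fallback: reorder so that no ynone is present during diene formation. Carry C4 as a Weinreb amide through O-alkenylation and silylation, then unveil the ynone last with ethynylmagnesium bromide.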